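The constants used here were chosen freely, and the outcome is calculated.

4 questions stand here, and I answer them through one quantity.

J 11 mM; Q 1.1 µM; G 0.57 µM

    J + Q → D + Q, rate k1*[J]*[Q]/(1 + ([J]/Km1)) (Km1 = 7.6 mM, k1 = 7.6 × 10⁵ /M/h)
    Q ⇌ Z (K2 = 3.9, k2 = 0.27 /h)
    Q + G ⇌ Q.G (K3 = 7.1 × 10⁶ /M, k3 = 6.2 × 10⁵ /M/h)

- the form that holds most of the catalyst when 50% of the J are converted (Q / Z / Q.G)
- its share of the catalyst then
- factor on the rate of making D when 50% of the J are converted if Q is charged twice over
- factor on the rate when 50% of the J are converted if Q is charged at 12 µM instead

Step 1 consumes J at a rate proportional to free Q, so dividing its rate law by the J term and integrating gives the dose of free Q, the time-integral of free Q needed to reach a given conversion: (ln(J charged/J left) + J used/Km1)/k1. For 50% conversion of this J, the dose is 1.86 µM·h, whatever the charge of Q.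

In this flask free Q falls from its charge towards a floor, at first at 0.623 /h per Q, the forward rates of steps 2 and 3 together with G as charged. Putting a first floor back into the balance of G gives a floor of 0.156 µM.

My small table has 2 columns, a guessed time and the mean free Q over it on an exponential fall to that floor. The first row takes the full charge, which gives 1.69 h and a mean of 0.739 µM. The dose over that mean gives the second row, 2.52 h and 0.632 µM. The third row has 2.95 h and 0.587 µM, and the next time is 3.17 h. Each correction is about half the one before, so the corrections still to come add up to about the last one, and I commit to 3.40 h.

Free Q then stands near 0.270 µM. If I roughly put Q.G at the value my floor leaves it, 0.337 µM, Z holds the remaining 0.494 µM, which is 44.9% of the catalyst, and on this estimate it leads.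

With the same J charged, J is equal at equal conversion, so a rate factor is a factor on free Q. For one round, I take the time in which each larger charge delivers the dose, let free Q decay from that charge over this time at the first rate per Q, and divide by my free Q above, which gives 4.81 for the doubled charge and 40.4 for 12 µM.

The forecast, “with Z only narrowly ahead”, gives Z at 40%, with factors 4.3 and 34, so its share and factors are lower than mine.

The flask gives Z at 40.0%, with factors 4.19 and 34.7. It reaches 50% conversion at 3.26 h, against my 3.40 h, so the dose corresponds to a mean free Q of 0.571 µM over that time. The flask charged at 12 µM needs the same dose, which its full charge would deliver in 0.155 h, and over that time the forward direction of step 2 alone would move about 4.19% of Q into Z. At that conversion, 92.6% of its catalyst is Q.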